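**Plan**
1. The retrosynthesis cuts O1–C2 and C3–C4 of the methyl-bearing dihydropyran (O1, C2, C3, C4, C4a, C9a). This ring is fused to a tropolone through the enol-oxygen carbon C9a and its neighbour C4a and carries trans C2-dienyl and C3-methyl groups, so it is the oxa-[4+2] adduct of a tropolone o-quinone methide (O=C9a–C4a=CH2) with an E-propenyl group, as in the presumed biosynthesis.
2. The dienophile 18 is cut at O1'–C9a' of the other pyran (alkoxide addition–elimination on a 4-methoxytropone) and at the carbinol C–C bond (trienylzinc plus aldehyde).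
3. Both tropolones come from one bromotropolone 6, made from 2-methylanisole by Birch reduction, dibromocarbene addition and oxidative ring expansion.
4. Forward order: seven-membered ring (6), then the unsubstituted pyran (18), then the methyl-bearing pyran last, by the cycloaddition that also joins the two halves.
5. Stereochemistry: C2' (R) comes from a ligand-controlled alkenylzinc addition and is carried on with retention; C2/C3 are trans from the E-alkene in a suprafacial cycloaddition, and their absolute sense comes from a chiral Brønsted acid.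

Key step: step 13

Remark: methylation of 6 may also give the other tropolone O-methyl regioisomer; it reacts in the same way in the later steps and converges at 9 and 18, so the route is written for the isomer drawn.
Remark: (−)-MIB is taken to deliver the alkenyl group to the Si face of 11 (giving 3R) and (R)-TRIP to give the (2R,3R) adduct; if either sense is opposite, the antipodal ligand or acid is used.

**Step 1**
Reactants: 1 2-methylanisole
Product: 2 1-methoxy-2-methylcyclohexa-1,4-diene
Conditions: Li, liq. NH3, t-BuOH, THF, −78 → −33 °C; then H2O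
Reagents that add atoms: none
Why: Birch reduction of an alkyl aryl ether leaves methoxy and methyl on the retained tetrasubstituted double bond and gives the 2,5-dihydro enol ether, with no stereocentre formed.

**Step 2**
Reactants: 2 1-methoxy-2-methylcyclohexa-1,4-diene
Product: 3 rac-7,7-dibromo-1-methoxy-6-methylbicyclo[4.1.0]hept-3-ene
Conditions: CHBr3, KOt-Bu, pentane, −20 → 0 °C
Reagents that add atoms: bromoform, BrC(Br)Br
Why: Electrophilic dibromocarbene undergoes [2+1] cycloaddition at the electron-rich tetrasubstituted enol ether double bond in preference to the isolated cis-alkene; the ring fusion is necessarily cis and the racemic centres are destroyed in step 4.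

**Step 3**
Reactants: 3 rac-7,7-dibromo-1-methoxy-6-methylbicyclo[4.1.0]hept-3-ene
Product: 4 rac-7,7-dibromo-1-methoxy-6-methylbicyclo[4.1.0]heptane-3,4-diol (cis-diol)
Conditions: OsO4 (2 mol%), NMO, acetone/H2O, rt
Reagents that add atoms: N-methylmorpholine N-oxide, C[N+]1([O-])CCOCC1; water, O
Why: Catalytic osmium tetroxide syn-dihydroxylation of the remaining disubstituted alkene runs under neutral conditions that should leave the alkoxy gem-dibromocyclopropane intact, and the diol stereocentres are removed in step 4.

**Step 4**
Reactants: 4 rac-7,7-dibromo-1-methoxy-6-methylbicyclo[4.1.0]heptane-3,4-diol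
Product: 6 5-bromo-2-hydroxy-4-methoxy-6-methylcyclohepta-2,4,6-trien-1-one, via cyclopropane-fused diketone 5 (not isolated)
Conditions: DMSO, TFAA, CH2Cl2, −60 °C; Et3N, −60 °C → rt
Reagents that add atoms: none
Why: Swern-type oxidation of the cis-diol gives the α-diketone, whose enolisation triggers methoxy-assisted disrotatory electrocyclic opening of the gem-dibromocyclopropane with net loss of HBr, a known ring expansion of 7,7-dihalobicyclo[4.1.0]heptane-3,4-diols to halotropolones that places Br on the inserted carbon between C–OMe and C–Me.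

**Step 5**
Reactants: 6 5-bromo-2-hydroxy-4-methoxy-6-methylcyclohepta-2,4,6-trien-1-one
Product: 7 5-bromo-2,4-dimethoxy-6-methylcyclohepta-2,4,6-trien-1-one
Conditions: MeI, K2CO3, acetone, reflux
Reagents that add atoms: iodomethane, CI
Why: Williamson O-methylation of the acidic tropolone hydroxyl masks the chelating hydroxy ketone for the palladium steps.

**Step 6**
Reactants: 7 5-bromo-2,4-dimethoxy-6-methylcyclohepta-2,4,6-trien-1-one
Product: 8 5-(hydroxymethyl)-2,4-dimethoxy-6-methylcyclohepta-2,4,6-trien-1-one
Conditions: Bu3SnCH2OH, Pd(PPh3)4 (5 mol%), dioxane, 100 °C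
Reagents that add atoms: (tributylstannyl)methanol, CCCC[Sn](CCCC)(CCCC)CO
Why: Migita–Kosugi–Stille coupling with (tributylstannyl)methanol is an established direct hydroxymethylation of aryl and vinyl bromides under neutral conditions and should serve for the electron-poor bromotropone.

**Step 7**
Reactants: 8 5-(hydroxymethyl)-2,4-dimethoxy-6-methylcyclohepta-2,4,6-trien-1-one
Product: 9 2,4-dihydroxy-5-(hydroxymethyl)-6-methylcyclohepta-2,4,6-trien-1-one
Conditions: 0.5 M H2SO4, H2O/dioxane, high dilution, 70 °C
Reagents that add atoms: water, O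
Why: Acid-catalysed hydrolysis by addition–elimination of water at the two vinylogous ester carbons cleaves both methyl ethers as for tropolone methyl ethers generally, and dilute aqueous medium should return any benzylic cation to the alcohol.

**Step 8**
Reactants: 7 5-bromo-2,4-dimethoxy-6-methylcyclohepta-2,4,6-trien-1-one; 10 allyl alcohol
Product: 11 2,4-dimethoxy-6-methyl-5-(3-oxopropyl)cyclohepta-2,4,6-trien-1-one
Conditions: Pd(OAc)2 (5 mol%), Bu4NCl, NaHCO3, DMF, 80 °C
Reagents that add atoms: none
Why: Mizoroki–Heck reaction of an aryl-type bromide with allyl alcohol, in which β-hydride elimination towards the carbinol carbon and tautomerisation deliver the 3-arylpropanal directly.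

**Step 9**
Reactants: 12 (2E,4E)-hexa-2,4-dienal
Product: 13 (3E,5E)-hepta-3,5-dien-1-yne
Conditions: TMSCHN2, n-BuLi, THF, −78 °C → rt
Reagents that add atoms: trimethylsilyldiazomethane, C[Si](C)(C)C=[N+]=[N-]
Why: Colvin rearrangement, in which lithiated trimethylsilyldiazomethane adds 1,2 to the enal, Peterson elimination and loss of N2 give an alkylidene carbene, and 1,2-hydrogen shift gives the terminal enyne without touching the E,E-diene.

**Step 10**
Reactants: 13 (3E,5E)-hepta-3,5-dien-1-yne; 11 2,4-dimethoxy-6-methyl-5-(3-oxopropyl)cyclohepta-2,4,6-trien-1-one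
Product: 16 5-[(3R,4E,6E,8E)-3-hydroxydeca-4,6,8-trien-1-yl]-2,4-dimethoxy-6-methylcyclohepta-2,4,6-trien-1-one, via trienylborane 14 (not isolated), via trienylzinc 15 (not isolated)
Conditions: Cy2BH (cyclohexene, BH3·SMe2), PhMe, 0 °C → rt; Et2Zn, −78 °C; (−)-MIB (5 mol%), then 11, −20 → 0 °C; aq. NH4Cl
Reagents that add atoms: none
Why: syn-Hydroboration of the terminal alkyne gives the (E)-alkenylborane, boron-to-zinc transmetalation gives the alkenyl(ethyl)zinc, and the amino alcohol-catalysed enantioselective alkenylzinc addition to the aliphatic aldehyde sets the carbinol centre as R by ligand control, the tropone carbonyl being inert to organozincs.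

**Step 11**
Reactants: 16 5-[(3R,4E,6E,8E)-3-hydroxydeca-4,6,8-trien-1-yl]-2,4-dimethoxy-6-methylcyclohepta-2,4,6-trien-1-one
Product: 17 (2R)-2-[(1E,3E,5E)-hepta-1,3,5-trien-1-yl]-8-methoxy-5-methyl-3,4-dihydrocyclohepta[b]pyran-7(2H)-one
Conditions: NaH (0.2 equiv), THF, 4 Å MS, 0 °C → rt
Reagents that add atoms: none
Why: Base-catalysed intramolecular addition–elimination (vinylogous transesterification, the tropone counterpart of an SNAr etherification) lets the secondary alkoxide add to C4 of the 4-methoxytropone in a six-membered ring closure with loss of methoxide, so the carbinol C–O bond is untouched and the R centre is retained.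

**Step 12**
Reactants: 17 (2R)-2-[(1E,3E,5E)-hepta-1,3,5-trien-1-yl]-8-methoxy-5-methyl-3,4-dihydrocyclohepta[b]pyran-7(2H)-one
Product: 18 (2R)-2-[(1E,3E,5E)-hepta-1,3,5-trien-1-yl]-8-hydroxy-5-methyl-3,4-dihydrocyclohepta[b]pyran-7(2H)-one
Conditions: 1 M NaOH, THF/H2O, 40 °C; then aq. NaH2PO4 to pH 5, 0 °C
Reagents that add atoms: sodium hydroxide, [Na+].[OH-]
Why: Hydroxide addition–elimination at C8 (saponification of the tropolone methyl ether, a vinylogous ester) releases the tropolone, while the trienylic ether and its stereocentre are stable to base.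

**Step 13**
Reactants: 9 2,4-dihydroxy-5-(hydroxymethyl)-6-methylcyclohepta-2,4,6-trien-1-one; 18 (2R)-2-[(1E,3E,5E)-hepta-1,3,5-trien-1-yl]-8-hydroxy-5-methyl-3,4-dihydrocyclohepta[b]pyran-7(2H)-one
Product: 20 (2R,3R)-8-hydroxy-2-[(1E,3E)-4-[(2R)-8-hydroxy-5-methyl-7-oxo-2,3,4,7-tetrahydrocyclohepta[b]pyran-2-yl]buta-1,3-dien-1-yl]-3,5-dimethyl-3,4-dihydrocyclohepta[b]pyran-7(2H)-one, via tropolone o-quinone methide 19 (not isolated)
Conditions: (R)-TRIP (10 mol%), 4 Å MS, CH2Cl2, 0 °C → rt; 9 (2 equiv) added in portions
Reagents that add atoms: none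
Why: Proposed new method: the acid should ionise the benzylic C–OH of 9 to the o-quinone methide 19, held as a hydrogen-bonded contact ion pair with the chiral phosphate, and the E-propenyl terminus of 18 should add to it in an asynchronous inverse-electron-demand oxa-[4+2] cycloaddition (C–C bond to the exocyclic CH2 leading, the C9a carbonyl oxygen collapsing on the developing pentadienyl cation) that restores the tropolone; the closest known reaction types are the thermal biomimetic cycloaddition of tropolone o-quinone methides with alkenes and the chiral phosphoric acid-catalysed [4+2] cycloadditions of in situ generated o-quinone methides with styrenes, vinyl sulfides and unactivated alkenes. The dihydropyran closes in this single intermolecular [4+2] event (four atoms O=C–C=CH2 from 19, two from the alkene), which forms C3–C4 and O1–C2. C2 and C3 are set relative to each other by the E geometry of the alkene in the suprafacial addition (trans dienyl/methyl), and their absolute sense by the chiral anion, which shields one face of the bound o-quinone methide; the remote C2' centre of 18 exerts no bias, so control is by the reagent alone. The step needs site selectivity among three C=C bonds, which the substrate secures because the propenyl end is the least hindered and most electron-rich alkene (the C1'=C2' end is deactivated and shielded by the allylic ring oxygen), and regioselectivity, secured because bond formation at the methyl-bearing carbon places the developing cation next to the diene. A mild acid at or below room temperature is chosen so that the dienylic C–O bonds of 18 and 20 should not ionise.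

**Compound list**
1 | 2-methylanisole | COc1ccccc1C | starting material
2 | 1-methoxy-2-methylcyclohexa-1,4-diene | COC1=C(C)CC=CC1 | intermediate
3 | rac-7,7-dibromo-1-methoxy-6-methylbicyclo[4.1.0]hept-3-ene (cis-fused) | COC12CC=CCC1(C)C2(Br)Br | intermediate
4 | rac-7,7-dibromo-1-methoxy-6-methylbicyclo[4.1.0]heptane-3,4-diol (cis-diol, mixture of facial isomers) | COC12CC(O)C(O)CC1(C)C2(Br)Br | intermediate
5 | 7,7-dibromo-1-methoxy-6-methylbicyclo[4.1.0]heptane-3,4-dione (formed in situ) | COC12CC(=O)C(=O)CC1(C)C2(Br)Br | intermediate
6 | 5-bromo-2-hydroxy-4-methoxy-6-methylcyclohepta-2,4,6-trien-1-one | COc1cc(O)c(=O)cc(C)c1Br | intermediate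
7 | 5-bromo-2,4-dimethoxy-6-methylcyclohepta-2,4,6-trien-1-one | COc1cc(OC)c(=O)cc(C)c1Br | intermediate
8 | 5-(hydroxymethyl)-2,4-dimethoxy-6-methylcyclohepta-2,4,6-trien-1-one | COc1cc(OC)c(=O)cc(C)c1CO | intermediate
9 | 2,4-dihydroxy-5-(hydroxymethyl)-6-methylcyclohepta-2,4,6-trien-1-one | Cc1cc(=O)c(O)cc(O)c1CO | intermediate
10 | allyl alcohol (prop-2-en-1-ol) | C=CCO | starting material
11 | 2,4-dimethoxy-6-methyl-5-(3-oxopropyl)cyclohepta-2,4,6-trien-1-one | COc1cc(OC)c(=O)cc(C)c1CCC=O | intermediate
12 | (2E,4E)-hexa-2,4-dienal (sorbaldehyde) | C/C=C/C=C/C=O | starting material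
13 | (3E,5E)-hepta-3,5-dien-1-yne | C#C/C=C/C=C/C | intermediate
14 | dicyclohexyl[(1E,3E,5E)-hepta-1,3,5-trien-1-yl]borane (formed in situ) | C/C=C/C=C/C=C/B(C1CCCCC1)C1CCCCC1 | intermediate
15 | ethyl[(1E,3E,5E)-hepta-1,3,5-trien-1-yl]zinc (formed in situ) | CC[Zn]/C=C/C=C/C=C/C | intermediate
16 | 5-[(3R,4E,6E,8E)-3-hydroxydeca-4,6,8-trien-1-yl]-2,4-dimethoxy-6-methylcyclohepta-2,4,6-trien-1-one | COc1cc(OC)c(=O)cc(C)c1CC[C@@H](O)/C=C/C=C/C=C/C | intermediate
17 | (2R)-2-[(1E,3E,5E)-hepta-1,3,5-trien-1-yl]-8-methoxy-5-methyl-3,4-dihydrocyclohepta[b]pyran-7(2H)-one | C/C=C/C=C/C=C/[C@H]1CCc2c(C)cc(=O)c(OC)cc2O1 | intermediate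
18 | (2R)-2-[(1E,3E,5E)-hepta-1,3,5-trien-1-yl]-8-hydroxy-5-methyl-3,4-dihydrocyclohepta[b]pyran-7(2H)-one | C/C=C/C=C/C=C/[C@H]1CCc2c(C)cc(=O)c(O)cc2O1 | intermediate
19 | 2-hydroxy-6-methyl-5-methylidenecyclohepta-2,6-diene-1,4-dione (tropolone o-quinone methide, formed in situ) | C=C1C(C)=CC(=O)C(O)=CC1=O | intermediate
20 | (2R,3R)-8-hydroxy-2-[(1E,3E)-4-[(2R)-8-hydroxy-5-methyl-7-oxo-2,3,4,7-tetrahydrocyclohepta[b]pyran-2-yl]buta-1,3-dien-1-yl]-3,5-dimethyl-3,4-dihydrocyclohepta[b]pyran-7(2H)-one (CNP0332980.1) | Cc1cc(=O)c(O)cc2c1C[C@@H](C)[C@H](/C=C/C=C/[C@H]1CCc3c(C)cc(=O)c(O)cc3O1)O2 | target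

**Step count and risks**
Total step count: 13.
Longest linear sequence: 10 steps (steps 1, 2, 3, 4, 5, 8, 10, 11, 12, 13).

Steps most likely to fail:

Step 13. The chiral acid may not discriminate the two faces of the propenyl terminus, since the hydrocarbon triene offers it no binding site. It may also ionise the trienylic C2'–O bond of 18 and scramble that centre, or the o-quinone methide may oligomerise faster than it is trapped. The fallback uses known chemistry, sets out from 9 and 18 and gives up both asymmetric induction and the acid. Thermal dehydration of 9 in p-xylene at 140 °C (sealed tube, BHT, 9 added slowly) should generate 19 under neutral conditions. The uncatalysed hetero-Diels–Alder reaction, the established mode of reaction of tropolone o-quinone methides with alkenes, should then give only trans adducts. Because 18 is a single enantiomer, the two products are diastereomers: 20 and (2S,3S)-8-hydroxy-2-[(1E,3E)-4-[(2R)-8-hydroxy-5-methyl-7-oxo-2,3,4,7-tetrahydrocyclohepta[b]pyran-2-yl]buta-1,3-dien-1-yl]-3,5-dimethyl-3,4-dihydrocyclohepta[b]pyran-7(2H)-one F1. Preparative HPLC should separate them, and the route is rejoined at 20.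

Step 7. In hot aqueous acid the benzylic alcohol of 9 may ionise and the product may condense with itself, or the C4 ether may be cleaved incompletely. The fallback sets out from 6 and changes the protecting-group plan so that the ethers are cleaved before the hydroxymethyl group exists. Hydrolysis of 6 (2 M H2SO4, dioxane, 90 °C) should give 5-bromo-2,4-dihydroxy-6-methylcyclohepta-2,4,6-trien-1-one F2. Silylation of both acidic hydroxyls (TBSCl, imidazole, DMF) should give 5-bromo-2,4-bis(tert-butyldimethylsilyloxy)-6-methylcyclohepta-2,4,6-trien-1-one F3. The Stille hydroxymethylation of step 6 applied to F3 should give 2,4-bis(tert-butyldimethylsilyloxy)-5-(hydroxymethyl)-6-methylcyclohepta-2,4,6-trien-1-one F4. Fluoride (TBAF buffered with AcOH, THF, 0 °C) should then release the triol under conditions in which no benzylic cation can form, and the route is rejoined at 9.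

Step 8. Oxidative addition at the bromide flanked by methoxy and methyl may be slow, insertion may occur with the wrong regiochemistry, or the product aldehyde may undergo aldol condensation under the basic conditions. The fallback sets out from 7 and replaces the Heck reaction by an sp2–sp3 cross-coupling with a masked aldehyde. Negishi coupling with commercial 2-(1,3-dioxolan-2-yl)ethylzinc bromide (Pd(OAc)2, SPhos, THF, 60 °C) should give 5-[2-(1,3-dioxolan-2-yl)ethyl]-2,4-dimethoxy-6-methylcyclohepta-2,4,6-trien-1-one F5. Mild acetal cleavage (PPTS, wet acetone, 50 °C) should then give the aldehyde, and the route is rejoined at 11.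

**Further compounds**
F1 | step 13 | (2S,3S)-8-hydroxy-2-[(1E,3E)-4-[(2R)-8-hydroxy-5-methyl-7-oxo-2,3,4,7-tetrahydrocyclohepta[b]pyran-2-yl]buta-1,3-dien-1-yl]-3,5-dimethyl-3,4-dihydrocyclohepta[b]pyran-7(2H)-one | Cc1cc(=O)c(O)cc2c1C[C@H](C)[C@@H](/C=C/C=C/[C@H]1CCc3c(C)cc(=O)c(O)cc3O1)O2
F2 | step 7 | 5-bromo-2,4-dihydroxy-6-methylcyclohepta-2,4,6-trien-1-one | Cc1cc(=O)c(O)cc(O)c1Br
F3 | step 7 | 5-bromo-2,4-bis(tert-butyldimethylsilyloxy)-6-methylcyclohepta-2,4,6-trien-1-one | Cc1cc(=O)c(O[Si](C)(C)C(C)(C)C)cc(O[Si](C)(C)C(C)(C)C)c1Br
F4 | step 7 | 2,4-bis(tert-butyldimethylsilyloxy)-5-(hydroxymethyl)-6-methylcyclohepta-2,4,6-trien-1-one | Cc1cc(=O)c(O[Si](C)(C)C(C)(C)C)cc(O[Si](C)(C)C(C)(C)C)c1CO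
F5 | step 8 | 5-[2-(1,3-dioxolan-2-yl)ethyl]-2,4-dimethoxy-6-methylcyclohepta-2,4,6-trien-1-one | COc1cc(OC)c(=O)cc(C)c1CCC1OCCO1
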